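**Assumptions.** The target SMILES is read as methyl (2R)-2-[(3S,6R)-6-methyl-6-[2-(2,6,6-trimethyl-3-oxocyclohex-1-en-1-yl)ethyl]-1,2-dioxan-3-yl]propanoate. Chiral reagent 9 and the IDPi acid are made by their standard procedures from commercial materials and are not counted as steps. For the IDPi acid, the antipode that gives 6R is meant, to be identified in the first experiment.

## Retrosynthetic overview

1. Target 18 ⇐ vinyl-dioxane 14: the CO2Me group comes from oxidative cleavage of a vinyl group (masked carboxyl), then esterification.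
2. The 1,2-dioxane is the only ring made in the route (the cyclohexenone ring is bought with 1). It is closed at the C6–O bond by a catalyst-controlled Markovnikov addition of the secondary hydroperoxide 13 to a 1,1-disubstituted alkene, which sets quaternary C6.
3. The C3–OOH bond of 13 ⇐ SN2 inversion of the mesylate of anti-homoallylic alcohol 11; C2 and C3 come from an asymmetric anti-crotylation of aldehyde 8.
4. Aldehyde 8 ⇐ B-alkyl Suzuki coupling of vinyl triflate 4 with acrolein diethyl acetal; 4 ⇐ dihydro-β-ionone 1 by kinetic enol triflation and ring allylic oxidation.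

## Route

Step 1
Reactants: 1 dihydro-β-ionone, 4-(2,6,6-trimethylcyclohex-1-en-1-yl)butan-2-one
Product: 3 4-(2,6,6-trimethylcyclohex-1-en-1-yl)but-1-en-2-yl trifluoromethanesulfonate, via lithium enolate 2 (not isolated)
Conditions: LiN(iPr)2 (LDA, 1.1 equiv), THF, −78 °C; then PhNTf2 (1.1 equiv), −78 → 0 °C
Reagents that add atoms: N-phenylbis(trifluoromethanesulfonimide), O=S(=O)(N(c1ccccc1)S(=O)(=O)C(F)(F)F)C(F)(F)F
Why: Kinetic deprotonation of a methyl ketone by LDA takes place at CH3 (typically 9:1 or better) and O-triflation of the terminal enolate gives the 1,1-disubstituted vinyl triflate (regioselective enol triflate formation); the tetrasubstituted ring alkene is inert.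

Step 2
Reactants: 3 4-(2,6,6-trimethylcyclohex-1-en-1-yl)but-1-en-2-yl trifluoromethanesulfonate
Product: 4 4-(2,6,6-trimethyl-3-oxocyclohex-1-en-1-yl)but-1-en-2-yl trifluoromethanesulfonate
Conditions: Rh2(cap)4 (cap = caprolactamate, 1 mol%), t-BuOOH (70% aq, 5 equiv), K2CO3 (0.5 equiv), CH2Cl2, rt
Reagents that add atoms: tert-butyl hydroperoxide, CC(C)(C)OO
Why: Dirhodium caprolactamate/TBHP allylic C–H oxidation (tert-butylperoxyl radical H-abstraction, then collapse of the mixed peroxide to the enone) attacks the ring CH2 next to the electron-rich tetrasubstituted alkene, whereas the chain CH2 on the other alkene carbon is shielded by the gem-dimethyl group and the vinyl triflate is electron-poor; the new enone also deactivates the ring alkene towards the later acid and ozone steps.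

Step 3
Reactants: 4 4-(2,6,6-trimethyl-3-oxocyclohex-1-en-1-yl)but-1-en-2-yl trifluoromethanesulfonate; 5 acrolein diethyl acetal (3,3-diethoxyprop-1-ene)
Product: 8 4-methylidene-6-(2,6,6-trimethyl-3-oxocyclohex-1-en-1-yl)hexanal, via alkylborane 6 (not isolated), via diethyl acetal 7 (not isolated)
Conditions: 5, 9-BBN-H (1.1 equiv), THF, 0 °C → rt; then 4, Pd(dppf)Cl2 (5 mol%), K3PO4 (3 M aq, 3 equiv), THF, 60 °C; then 1 M HCl, THF, rt
Reagents that add atoms: water, O
Why: 9-BBN adds anti-Markovnikov to 5 and the primary alkylborane undergoes B-alkyl Suzuki–Miyaura coupling with the vinyl triflate (oxidative addition of zerovalent palladium into C–OTf, base-assisted transmetalation, reductive elimination), after which the diethyl acetal is hydrolysed in the acidic work-up; no stereocentre is formed.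

Step 4
Reactants: 8 4-methylidene-6-(2,6,6-trimethyl-3-oxocyclohex-1-en-1-yl)hexanal; 9 diisopropyl (4R,5R)-2-[(2E)-but-2-en-1-yl]-1,3,2-dioxaborolane-4,5-dicarboxylate (Roush (E)-crotylboronate of (R,R)-diisopropyl tartrate)
Product: 11 (3S,4R)-3-methyl-7-methylidene-9-(2,6,6-trimethyl-3-oxocyclohex-1-en-1-yl)non-1-en-4-ol, via borate ester 10 (not isolated)
Conditions: 9 (1.5 equiv), 4 Å MS, toluene, −78 °C; then aq NaHCO3, rt
Reagents that add atoms: none
Why: Roush asymmetric crotylboration through a closed chair transition state, in which the (E)-crotyl geometry gives the 3,4-anti product and the (R,R)-tartrate directs attack on the si face of the aldehyde to give 3S,4R (about 85–90% ee, dr above 95:5) while the ketone is untouched at −78 °C; the minor enantiomer becomes a separable diastereomer in step 7.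

Step 5
Reactants: 11 (3S,4R)-3-methyl-7-methylidene-9-(2,6,6-trimethyl-3-oxocyclohex-1-en-1-yl)non-1-en-4-ol
Product: 12 (3S,4R)-3-methyl-7-methylidene-9-(2,6,6-trimethyl-3-oxocyclohex-1-en-1-yl)non-1-en-4-yl methanesulfonate
Conditions: MsCl (1.3 equiv), Et3N (2 equiv), CH2Cl2, 0 °C
Reagents that add atoms: methanesulfonyl chloride, CS(=O)(=O)Cl
Why: O-Sulfonylation of the secondary alcohol (mesylate formation) proceeds with retention and provides the leaving group for the peroxide displacement.

Step 6
Reactants: 12 (3S,4R)-3-methyl-7-methylidene-9-(2,6,6-trimethyl-3-oxocyclohex-1-en-1-yl)non-1-en-4-yl methanesulfonate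
Product: 13 (3S,4S)-4-hydroperoxy-3-methyl-7-methylidene-9-(2,6,6-trimethyl-3-oxocyclohex-1-en-1-yl)non-1-ene
Conditions: 50% aq H2O2 (30 equiv), KOH (1.5 equiv), MeOH/THF, 0 °C → rt
Reagents that add atoms: hydrogen peroxide, OO
Why: Williams–Mosher-type SN2 displacement of the secondary mesylate by hydroperoxide anion (a strong α-effect nucleophile but a weak base) inverts C4 from R to S, which is the C3 configuration of the target; no acidifying group sits next to the leaving group and the hindered tetrasubstituted enone resists nucleophilic epoxidation.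

Step 7
Reactants: 13 (3S,4S)-4-hydroperoxy-3-methyl-7-methylidene-9-(2,6,6-trimethyl-3-oxocyclohex-1-en-1-yl)non-1-ene
Product: 14 (3S,6R)-3-[(2S)-but-3-en-2-yl]-6-methyl-6-[2-(2,6,6-trimethyl-3-oxocyclohex-1-en-1-yl)ethyl]-1,2-dioxane
Conditions: the appropriate enantiomer of the IDPi Brønsted acid (imidodiphosphorimidate built from two 3,3'-diaryl-BINOL units with N-triflyl groups, 5 mol%), 5 Å MS, cyclohexane, 40 °C
Reagents that add atoms: none
Why: Proposed new method: the confined chiral IDPi acid protonates the 1,1-disubstituted alkene (the only alkene basic enough, since the enone and vinyl groups are not) while a basic sulfonyl oxygen of its anion accepts the O–H proton of the hydroperoxide, so that the C–H and C6–O bonds form in one asynchronous Markovnikov 6-exo event inside the chiral pocket and quaternary C6 is fixed as R (chair with the C3 side chain equatorial and the methyl derived from =CH2 axial, a mild substrate preference that the chosen catalyst antipode reinforces); the closest known reaction types are the IDPi-catalysed asymmetric intramolecular hydroalkoxylation of unactivated 1,1-disubstituted alkenols to 2,2-disubstituted cyclic ethers and the classical acid-catalysed Markovnikov addition of hydroperoxides to alkenes, here extended to a hydroperoxide O–H nucleophile and to 1,2-dioxane formation.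

Step 8
Reactants: 14 (3S,6R)-3-[(2S)-but-3-en-2-yl]-6-methyl-6-[2-(2,6,6-trimethyl-3-oxocyclohex-1-en-1-yl)ethyl]-1,2-dioxane
Product: 17 (2R)-2-[(3S,6R)-6-methyl-6-[2-(2,6,6-trimethyl-3-oxocyclohex-1-en-1-yl)ethyl]-1,2-dioxan-3-yl]propanoic acid, via ozonide 15 (not isolated), via aldehyde 16 (not isolated)
Conditions: O3, CH2Cl2, −78 °C (Sudan Red 7B end point); Me2S (10 equiv), −78 °C → rt, then evaporate; NaClO2, NaH2PO4, 2-methylbut-2-ene, t-BuOH/H2O, 0 °C → rt
Reagents that add atoms: ozone, [O-][O+]=O; sodium chlorite, [Na+].[O-]Cl=O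
Why: Criegee ozonolysis is much faster at the monosubstituted vinyl group than at the electron-poor tetrasubstituted enone C=C, Me2S reduces the 1,2,4-trioxolane without touching the dialkyl peroxide, and the α-stereogenic β-peroxy aldehyde is oxidised at once under buffered Pinnick–Lindgren conditions (pH about 4) so that C2 is not epimerised.

Step 9
Reactants: 17 (2R)-2-[(3S,6R)-6-methyl-6-[2-(2,6,6-trimethyl-3-oxocyclohex-1-en-1-yl)ethyl]-1,2-dioxan-3-yl]propanoic acid
Product: 18 methyl diacarnoate A, methyl (2R)-2-[(3S,6R)-6-methyl-6-[2-(2,6,6-trimethyl-3-oxocyclohex-1-en-1-yl)ethyl]-1,2-dioxan-3-yl]propanoate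
Conditions: TMSCHN2 (1.5 equiv), MeOH/toluene (1:4), 0 °C
Reagents that add atoms: (trimethylsilyl)diazomethane, C[Si](C)(C)C=[N+]=[N-]
Why: Methyl ester formation with (trimethylsilyl)diazomethane (O-alkylation of the acid by the diazoalkane) is neutral and leaves the base- and reductant-sensitive 1,2-dioxane and the C2 centre untouched.

## Compound list

1 | dihydro-β-ionone, 4-(2,6,6-trimethylcyclohex-1-en-1-yl)butan-2-one | CC(=O)CCC1=C(C)CCCC1(C)C | starting material
2 | lithium 4-(2,6,6-trimethylcyclohex-1-en-1-yl)but-1-en-2-olate | [Li+].C=C([O-])CCC1=C(C)CCCC1(C)C | intermediate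
3 | 4-(2,6,6-trimethylcyclohex-1-en-1-yl)but-1-en-2-yl trifluoromethanesulfonate | C=C(OS(=O)(=O)C(F)(F)F)CCC1=C(C)CCCC1(C)C | intermediate
4 | 4-(2,6,6-trimethyl-3-oxocyclohex-1-en-1-yl)but-1-en-2-yl trifluoromethanesulfonate | C=C(OS(=O)(=O)C(F)(F)F)CCC1=C(C)C(=O)CCC1(C)C | intermediate
5 | acrolein diethyl acetal, 3,3-diethoxyprop-1-ene | C=CC(OCC)OCC | starting material
6 | 9-(3,3-diethoxypropyl)-9-borabicyclo[3.3.1]nonane | CCOC(OCC)CCB1C2CCCC1CCC2 | intermediate
7 | 3-(6,6-diethoxy-3-methylidenehexyl)-2,4,4-trimethylcyclohex-2-en-1-one | CCOC(OCC)CCC(=C)CCC1=C(C)C(=O)CCC1(C)C | intermediate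
8 | 4-methylidene-6-(2,6,6-trimethyl-3-oxocyclohex-1-en-1-yl)hexanal | O=CCCC(=C)CCC1=C(C)C(=O)CCC1(C)C | intermediate
9 | diisopropyl (4R,5R)-2-[(2E)-but-2-en-1-yl]-1,3,2-dioxaborolane-4,5-dicarboxylate | CC(C)OC(=O)[C@@H]1OB(C/C=C/C)O[C@H]1C(=O)OC(C)C | starting material
10 | diisopropyl (4R,5R)-2-{[(3S,4R)-3-methyl-7-methylidene-9-(2,6,6-trimethyl-3-oxocyclohex-1-en-1-yl)non-1-en-4-yl]oxy}-1,3,2-dioxaborolane-4,5-dicarboxylate | CC(C)OC(=O)[C@@H]1OB(O[C@H](CCC(=C)CCC2=C(C)C(=O)CCC2(C)C)[C@@H](C)C=C)O[C@H]1C(=O)OC(C)C | intermediate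
11 | (3S,4R)-3-methyl-7-methylidene-9-(2,6,6-trimethyl-3-oxocyclohex-1-en-1-yl)non-1-en-4-ol | C=C[C@H](C)[C@H](O)CCC(=C)CCC1=C(C)C(=O)CCC1(C)C | intermediate
12 | (3S,4R)-3-methyl-7-methylidene-9-(2,6,6-trimethyl-3-oxocyclohex-1-en-1-yl)non-1-en-4-yl methanesulfonate | C=C[C@H](C)[C@H](OS(C)(=O)=O)CCC(=C)CCC1=C(C)C(=O)CCC1(C)C | intermediate
13 | (3S,4S)-4-hydroperoxy-3-methyl-7-methylidene-9-(2,6,6-trimethyl-3-oxocyclohex-1-en-1-yl)non-1-ene | C=C[C@H](C)[C@@H](OO)CCC(=C)CCC1=C(C)C(=O)CCC1(C)C | intermediate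
14 | (3S,6R)-3-[(2S)-but-3-en-2-yl]-6-methyl-6-[2-(2,6,6-trimethyl-3-oxocyclohex-1-en-1-yl)ethyl]-1,2-dioxane | C=C[C@H](C)[C@@H]1CC[C@@](C)(CCC2=C(C)C(=O)CCC2(C)C)OO1 | intermediate
15 | (3S,6R)-6-methyl-3-[(1R)-1-(1,2,4-trioxolan-3-yl)ethyl]-6-[2-(2,6,6-trimethyl-3-oxocyclohex-1-en-1-yl)ethyl]-1,2-dioxane (both epimers at the trioxolane carbon) | O1COOC1[C@H](C)[C@@H]2CC[C@@](C)(CCC3=C(C)C(=O)CCC3(C)C)OO2 | intermediate
16 | (2R)-2-[(3S,6R)-6-methyl-6-[2-(2,6,6-trimethyl-3-oxocyclohex-1-en-1-yl)ethyl]-1,2-dioxan-3-yl]propanal | O=C[C@H](C)[C@@H]1CC[C@@](C)(CCC2=C(C)C(=O)CCC2(C)C)OO1 | intermediate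
17 | (2R)-2-[(3S,6R)-6-methyl-6-[2-(2,6,6-trimethyl-3-oxocyclohex-1-en-1-yl)ethyl]-1,2-dioxan-3-yl]propanoic acid | OC(=O)[C@H](C)[C@@H]1CC[C@@](C)(CCC2=C(C)C(=O)CCC2(C)C)OO1 | intermediate
18 | methyl diacarnoate A, methyl (2R)-2-[(3S,6R)-6-methyl-6-[2-(2,6,6-trimethyl-3-oxocyclohex-1-en-1-yl)ethyl]-1,2-dioxan-3-yl]propanoate | COC(=O)[C@H](C)[C@@H]1CC[C@@](C)(CCC2=C(C)C(=O)CCC2(C)C)OO1 | target

## Step count and risks

Total step count: 9. Longest linear sequence: 9 steps (1 → 18).

The three steps most likely to fail are steps 6, 7 and 8.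

**Step 6 (perhydrolysis of mesylate 12).** The carbon attacked is secondary and β-branched, E2 towards the allylic hydrogen would give a conjugated diene, and free alkaline H2O2 may slowly attack the enone or degrade the product. The fallback sets out from 12 and comes back at 13. It replaces free H2O2 by a masked peroxide nucleophile: the cesium salt of 2-methoxyprop-2-yl hydroperoxide (made with CsOH·H2O in DMF at 0 °C) displaces the mesylate with inversion to give the monoperoxyketal (3S,4S)-4-[(2-methoxypropan-2-yl)peroxy]-3-methyl-7-methylidene-9-(2,6,6-trimethyl-3-oxocyclohex-1-en-1-yl)non-1-ene F1. Aqueous AcOH/THF at rt then unmasks F1 to hydroperoxide 13 under non-basic conditions.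

**Step 7 (the proposed IDPi hydroperoxide cyclisation).** The strong acid may isomerise the exocyclic alkene without ring closure, may decompose the hydroperoxide, or may give poor control at C6. The fallback uses known chemistry, sets out from 13 and comes back at 14. Cycloperoxymercuration with Hg(OAc)2 (divalent mercury, 1.1 equiv, CH2Cl2, rt) closes the same C6–O bond in the same 6-exo Markovnikov sense and gives the organomercurial {(6S)-6-[(2S)-but-3-en-2-yl]-3-[2-(2,6,6-trimethyl-3-oxocyclohex-1-en-1-yl)ethyl]-1,2-dioxan-3-yl}methylmercury acetate F2 as both epimers at the quaternary carbon. Demercuration with NaBH4 in 2 M NaOH/CH2Cl2 at 0 °C gives 14 together with its C6 epimer, (3S,6S)-3-[(2S)-but-3-en-2-yl]-6-methyl-6-[2-(2,6,6-trimethyl-3-oxocyclohex-1-en-1-yl)ethyl]-1,2-dioxane F3, which is removed by chromatography. In this fallback C6 is secured by separation, not by a catalyst.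

**Step 8 (ozonolysis and chlorite oxidation).** Ozone must distinguish the vinyl group from the enone, and the β-peroxy aldehyde 16 can epimerise at C2 or lose the peroxide by β-elimination if it is handled for long. The fallback sets out from 14 and comes back at 16. It cleaves the vinyl group in two mild stages without ozone or an ozonide: OsO4 (2 mol%) with NMO in acetone/H2O dihydroxylates only the monosubstituted alkene to give 3-[(3S,6R)-6-methyl-6-[2-(2,6,6-trimethyl-3-oxocyclohex-1-en-1-yl)ethyl]-1,2-dioxan-3-yl]butane-1,2-diol F4 (both C2 epimers, C3 as in 14). NaIO4 in pH 7 buffered THF/H2O then cleaves F4 to aldehyde 16, which is oxidised at once with NaClO2 as in step 8.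

## Further compounds

F1 | step 6 | (3S,4S)-4-[(2-methoxypropan-2-yl)peroxy]-3-methyl-7-methylidene-9-(2,6,6-trimethyl-3-oxocyclohex-1-en-1-yl)non-1-ene | C=C[C@H](C)[C@@H](OOC(C)(C)OC)CCC(=C)CCC1=C(C)C(=O)CCC1(C)C
F2 | step 7 | {(6S)-6-[(2S)-but-3-en-2-yl]-3-[2-(2,6,6-trimethyl-3-oxocyclohex-1-en-1-yl)ethyl]-1,2-dioxan-3-yl}methylmercury acetate (both epimers at the quaternary carbon) | C=C[C@H](C)[C@@H]1CCC(C[Hg]OC(C)=O)(CCC2=C(C)C(=O)CCC2(C)C)OO1
F3 | step 7 | (3S,6S)-3-[(2S)-but-3-en-2-yl]-6-methyl-6-[2-(2,6,6-trimethyl-3-oxocyclohex-1-en-1-yl)ethyl]-1,2-dioxane | C=C[C@H](C)[C@@H]1CC[C@](C)(CCC2=C(C)C(=O)CCC2(C)C)OO1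
F4 | step 8 | 3-[(3S,6R)-6-methyl-6-[2-(2,6,6-trimethyl-3-oxocyclohex-1-en-1-yl)ethyl]-1,2-dioxan-3-yl]butane-1,2-diol (both C2 epimers) | OCC(O)[C@H](C)[C@@H]1CC[C@@](C)(CCC2=C(C)C(=O)CCC2(C)C)OO1
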